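## Structural features

The target 22 is a 2,2-dimethyl-2H-chromene: a benzene ring fused through the C4a–C8a bond to a 2H-pyran that holds the ring oxygen O1, the gem-dimethyl carbon C2 and the C3=C4 double bond. The benzene ring is a phloroglucinol whose three oxygens play three different roles: free hydroxyl at C5, methyl ether at C7 and ring oxygen at C8a. Its two carbon substituents, C4 of the pyran on C4a and the 3-oxo-3-phenylpropanoyl chain on C6, each sit between two oxygens, and only C8 carries hydrogen. There is no stereocenter, because C2 bears two methyl groups, so nothing stereochemical has to be set or preserved. The fragile parts are the electron-rich styrene-type C3=C4 olefin (acid, electrophiles, hydrogenation), the o-hydroxyaryl 1,3-diketone (cyclodehydration to a flavone under acid or heat, retro-Claisen cleavage in hot hydroxide) and the oxidisable arene with its open C8 position. The real difficulty is regiochemical: a carbon has to be placed on C4a between two oxygens, a second carbon on C6 rather than C8, and the pyran must close onto the C8a oxygen only. The key step answers this by building the benzene ring itself from a four-carbon cyclobutenone (C6, C7, C8, C8a) and a two-carbon ynol ether (C4a, C5). The prenyl carbon thereby lands on C4a, the C8a oxygen arrives as the free hydroxyl, the C5 oxygen as a silyl ether and the C7 oxygen as the methyl ether. Ring opening of the cyclobutenone gives the 1-methoxyvinyl ketene (methoxy on the internal vinyl carbon), not a 2-methoxyvinyl isomer, and only this connectivity puts the methoxy on C7 rather than C8.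

## Logic of the disconnections

22 to 20. The bond between the methylene carbon and the benzoyl carbon is cut. An o-hydroxyaryl methyl ketone plus a benzoyl electrophile is the classical retron of this diketone, and the forward reaction ends under base, so the acid-sensitive o-hydroxy diketone never meets acid and the C5 hydroxyl needs no protecting group. The gain is the loss of the whole phenyl ketone. The demand is C-acylation of the ketone enolate within dianion 21 (or O-acylation followed by O-to-C acyl transfer) and a mild quench.

20 to 19 to 18. After an oxidation-level adjustment, the bond between the carbonyl carbon and the methyl group is cut. A formyl group can be placed on C6 with full ortho control, whereas a direct Friedel–Crafts or Fries acetylation would have to choose between C6 and C8 and would expose the chromene olefin to Lewis acids. The gain is a one-carbon substituent on C6. The demand is addition of a methyl nucleophile to a phenoxide-bearing aldehyde and an oxidation that spares phenol and olefin; the stereocenter of 19 is transient.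

18 to 17. The C6–CHO bond is cut. In 17 the C5 hydroxyl has only one free ortho position, so a phenoxide-delivered formylation cannot go astray. The gain is an arene with no carbon substituent on C6. The demand is a chelation-controlled rather than a free electrophilic formylation, which could attack C8.

17 to 16 to 14. The O–Si bond is cut first, then the O1–C2 bond of the pyran, with the C3=C4 olefin going back to the prenyl olefin through 15. Oxidative cyclisation of an o-prenylphenol is reliable, and the silyl group on the C5 oxygen guarantees that only the C8a oxygen closes and shields the resorcinol from the oxidant. The gain is a monocyclic arene. The demand, met by the key step, is a free hydroxyl on the correct side of the prenyl group.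

14 to 5 and 9. Three ring bonds are cut: C4a–C8a and C5–C6 (the cycloaddition bonds) and C8–C8a (the former C1–C4 bond of 5, broken and re-formed). The arene falls into a strained C4 unit and an electron-rich C2 unit, each already carrying its oxygen in the right form, and C-prenylation of a phloroglucinol is avoided. The demands are regioselective ketene–alkyne union, thermal survival of 9 and closure of 12. The partners are kept as they are; the only design choices are triisopropylsilyl on the ynol oxygen (O-silylation of 8, stability to heat and to the later oxidant) and slow addition of 5.

5 to 4 to 1 and 2. The methyl–oxygen pairing is traced back to an alkoxy exchange, and the ring bonds C1–C2 and C3–C4 of 4 are cut as a (2+2) union of 1 with 3, generated in the flask from 2. This reaches commercial materials and avoids gaseous ketene. The demands are trapping of 3 before it dimerises and exchange without opening the four-membered ring.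

9 to 6. The O–Si bond is cut, and the alkyne carbon bearing the prenyl group is removed as a one-carbon insertion between the prenyl methylene and the carbonyl carbon of 6 (through 7 and 8). The gain is a commercial ester. The demands are addition to the ester faster than enolisation of its doubly activated methylene, and silylation of 8 on oxygen.

## Other disconnections considered

Alternative 1: The cut removes both bonds at the aryl ketone carbon of 22, C6–C(=O) and C(=O)–CH2. In the forward direction the C6 iodide A1 (from 17 by iodination and acetal protection), the enolate of acetophenone A2 and carbon monoxide A3 would be joined on a zerovalent palladium catalyst to give the protected diketone A4, and acid would then release 22.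
- In its favour: one catalytic event forms two C–C bonds and installs the whole side chain from very simple partners.
- Against it here: the carbon–iodine bond of A1 is flanked by two oxygen substituents on an electron-rich ring, so oxidative addition and the crowded aroylpalladium stage are both unfavourable. The diketone product can bind the metal. Iodination of 17 has no built-in preference for C6 over C8. The acetal must be removed with acid at exactly the stage where the o-hydroxy diketone is prone to cyclodehydration.
- Structure: this alternative only addresses the side chain and still needs a chromene synthesis such as steps 1 to 6.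
- Mechanism: it is more convergent than the four polar steps 7 to 10, and on that point it is the better plan.
- Step economy: iodination, protection, carbonylation and deprotection make four operations from 17, equal to steps 7 to 10.
- Overall it is weaker on regiochemical security and on acid exposure at the end.

Alternative 2: The cut is O1–C8a. In the forward direction the Z-configured tertiary allylic alcohol A6, reachable from aldehyde A5 by a Z-selective phosphonate olefination and double methyl addition to the resulting carboxylate function, would close onto one of its two equivalent C–Br bonds under palladium or copper catalysis to give bromochromene A7. Hydroxylation of the remaining C5 bromide would then deliver 17.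
- In its favour: symmetry removes any regiochemical question in the ring closure, only one hydroxyl is present so over-reaction is impossible, the arene is bought rather than built, and no ketene or strained ring is heated.
- Against it here: C–O bond formation from a tertiary alkoxide onto a doubly ortho-substituted aryl bromide is among the most demanding etherifications. The Z geometry must be made and kept, since the E isomer cannot cyclise and the tertiary allylic alcohol can ionise or transpose. The C5 oxygen arrives only after an extra carbon–bromine to carbon–oxygen conversion.
- Structure: the oxygens of A7 are not all in place, whereas 14 carries all three at the right oxidation level.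
- Mechanism: a catalytic cross-coupling at a hindered site stands against a pericyclic cascade that needs no catalyst.
- Step economy: about four steps from A5 to 17 against six (steps 1 to 6), so here the alternative is the better plan, as it is on the hazard profile of the early reagents.
- Overall the chosen plan is stronger on the certainty of the ring-forming event.

Alternative 3: The cut is the bond between the aryl ketone carbon and the methylene, with the diketone masked as an isoxazole. In the forward direction aldehyde A8 (18 protected as its methoxymethyl ether) would be converted to oxime A9 and oxidised to nitrile oxide A10. A (3+2) cycloaddition of A10 with phenylacetylene A11 would give isoxazole A12, and reductive N–O cleavage to the β-amino enone A13 followed by hydrolysis would unveil the diketone.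
- In its favour: the two ortho substituents shield the dipole A10 against self-condensation. Terminal alkynes add to nitrile oxides with dependable 3,5-regiochemistry. The isoxazole keeps the diketone locked while the phenol is unmasked, so acid never meets the free o-hydroxy diketone; on this point the alternative is the better design.
- Against it here: the oxidants that generate A10 can halogenate or oxidise the electron-rich ring at C8. The chromene olefin is a second, if poorer, dipolarophile. N–O cleavage must avoid hydrogenation conditions that would saturate C3=C4. Hydrolysis of A13 next to an ortho oxygen can divert to ring closure.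
- Structure: it uses the same aldehyde carbon as the chosen route and the same ring synthesis, so the two are equal there.
- Mechanism: a pericyclic cycloaddition plus two unmasking steps replaces an enolate acylation.
- Step economy: protection, oximation, cycloaddition, N–O cleavage, hydrolysis and deprotection make six operations from 18 against three (steps 8 to 10), so the chosen plan is clearly shorter.

Key step: step 4

Assumption: 22 is drawn as its diketo tautomer; in solution it should sit largely as the hydrogen-bonded enol, which is the same compound for this route.

## Route

Step 1
Reactants: 1 ethoxyacetylene; 2 acetyl chloride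
Product: 4 3-ethoxycyclobut-2-en-1-one, via ketene 3 (not isolated)
Conditions: Et3N, Et2O, 0 °C to rt, slow addition of 2
Reagents that add atoms: none
Why: Triethylamine dehydrochlorinates 2 to ketene 3, which is trapped in a regioselective ketene–alkyne (2+2) cycloaddition by the electron-rich ynol ether 1 (its unsubstituted carbon bonds to the ketene carbonyl carbon); generating 3 in the flask avoids handling ketene gas.

Step 2
Reactants: 4 3-ethoxycyclobut-2-en-1-one
Product: 5 3-methoxycyclobut-2-en-1-one
Conditions: MeOH (solvent), pyridinium p-toluenesulfonate (cat.), 0 °C to rt
Reagents that add atoms: methanol CO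
Why: Acid-catalysed vinylogous transesterification (addition of methanol at C3 to the mixed ketal, loss of ethanol), the same addition–elimination by which squarate esters exchange alkoxy groups, driven by methanol as solvent; the temperature is kept low so that the strained ring stays closed.

Step 3
Reactants: 6 ethyl 4-methylpent-3-enoate
Product: 9 triisopropyl[(5-methylhex-4-en-1-yn-1-yl)oxy]silane, via lithium dibromoenolate 7 (not isolated), via lithium ynolate 8 (not isolated)
Conditions: CH2Br2, lithium 2,2,6,6-tetramethylpiperidide, THF, −78 °C; LiN(SiMe3)2; n-BuLi, −78 °C to rt; i-Pr3SiCl, −78 °C to rt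
Reagents that add atoms: dibromomethane BrCBr; chlorotriisopropylsilane CC(C)[Si](Cl)(C(C)C)C(C)C
Why: Kowalski ester homologation: LiCHBr2 adds to the ester, the dibromo enolate 7 undergoes bromine–lithium exchange and 1,2-shift of the prenyl group to give ynolate 8, and the bulky silyl chloride caps 8 on oxygen rather than carbon.

Step 4
Reactants: 5 3-methoxycyclobut-2-en-1-one; 9 triisopropyl[(5-methylhex-4-en-1-yn-1-yl)oxy]silane
Product: 14 5-methoxy-2-(3-methylbut-2-en-1-yl)-3-[(triisopropylsilyl)oxy]phenol, via vinylketene 10 (not isolated), via vinylcyclobutenone 11 (not isolated), via dienylketene 12 (not isolated), via cyclohexadienone 13 (not isolated)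
Conditions: PhMe, 80 to 110 °C, argon, slow addition of 5 to 9 (1.2 equiv)
Reagents that add atoms: none
Why: This is the known Danheiser benzannulation of a cyclobutenone with a trialkylsilyloxyalkyne to a resorcinol monosilyl ether, driven by release of four-ring strain and by aromatisation. Thermal conrotatory 4π opening of 5 cleaves its C1–C4 bond and gives the 1-methoxyvinyl ketene 10, with the methoxy on the internal vinyl carbon. The polarised ynol ether 9 then adds across the ketene C=C in a regioselective (2+2) cycloaddition, its nucleophilic prenyl-bearing carbon bonding to the ketene carbonyl carbon (C4a–C8a) and its oxygen-bearing carbon to the ketene α-carbon (C5–C6), to give racemic 11. A second, reversible 4π opening gives dienylketene 12, and the isomer with C4a and C7 cis across C5=C6 closes by thermal disrotatory 6π electrocyclisation (C8–C8a) to 13, which tautomerises to phenol 14; this pericyclic closure forms the only new ring. No stereocenter remains, since the single sp3 center of 11 is destroyed on ring opening. The step needs regiocontrol in the (2+2) (secured by the oxygen polarisation of 9), preference for the alkyne over the trisubstituted prenyl olefin (ynol ethers are far better ketenophiles) and suppression of acylation of 14 by 10 (secured by slow addition of 5 to a slight excess of 9). As a result the ketene oxygen becomes the free C8a hydroxyl, the silyloxy carbon becomes C5 and the methoxy carbon becomes C7.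

Step 5
Reactants: 14 5-methoxy-2-(3-methylbut-2-en-1-yl)-3-[(triisopropylsilyl)oxy]phenol
Product: 16 triisopropyl[(7-methoxy-2,2-dimethyl-2H-chromen-5-yl)oxy]silane, via ortho-quinone methide 15 (not isolated)
Conditions: DDQ (1.1 equiv), PhMe, 80 °C
Reagents that add atoms: none
Why: Known oxidative cyclisation of o-prenylphenols: DDQ removes hydride from the benzylic–allylic CH2 next to the free hydroxyl to give ortho-quinone methide 15, which closes the pyran by oxa-6π electrocyclisation; only the C8a oxygen can take part because the C5 oxygen is silylated.

Step 6
Reactants: 16 triisopropyl[(7-methoxy-2,2-dimethyl-2H-chromen-5-yl)oxy]silane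
Product: 17 7-methoxy-2,2-dimethyl-2H-chromen-5-ol
Conditions: Bu4NF, THF, 0 °C; aq. NH4Cl
Reagents that add atoms: none
Why: Fluoride-mediated cleavage of the aryl silyl ether, driven by the strong Si–F bond, leaves the methyl ether and the chromene olefin untouched.

Step 7
Reactants: 17 7-methoxy-2,2-dimethyl-2H-chromen-5-ol
Product: 18 5-hydroxy-7-methoxy-2,2-dimethyl-2H-chromene-6-carbaldehyde
Conditions: MgCl2, Et3N, (CH2O)n, MeCN, reflux; cold 1 M HCl
Reagents that add atoms: formaldehyde (as paraformaldehyde) C=O
Why: Casnati–Skattebøl ortho-formylation: the magnesium phenoxide delivers formaldehyde to its ortho carbon through a chelate and the resulting benzylic alkoxide is oxidised by a second formaldehyde (Oppenauer-type hydride transfer); C6 is the only free ortho position of the C5 hydroxyl, so C8 is not attacked.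

Step 8
Reactants: 18 5-hydroxy-7-methoxy-2,2-dimethyl-2H-chromene-6-carbaldehyde
Product: 19 rac-6-(1-hydroxyethyl)-7-methoxy-2,2-dimethyl-2H-chromen-5-ol
Conditions: MeMgBr (3 equiv), THF, 0 °C; aq. NH4Cl
Reagents that add atoms: methylmagnesium bromide C[Mg]Br
Why: Grignard addition to the aldehyde after the first equivalent has deprotonated the phenol; the new carbinol stereocenter forms without control as a racemate and is erased in step 9.

Step 9
Reactants: 19 rac-6-(1-hydroxyethyl)-7-methoxy-2,2-dimethyl-2H-chromen-5-ol
Product: 20 1-(5-hydroxy-7-methoxy-2,2-dimethyl-2H-chromen-6-yl)ethan-1-one
Conditions: MnO2 (excess), CH2Cl2, rt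
Reagents that add atoms: none
Why: Activated manganese dioxide oxidises the benzylic secondary alcohol to the aryl methyl ketone under neutral conditions that tolerate the free phenol and the chromene olefin; the product is stabilised by its O–H···O=C hydrogen bond.

Step 10
Reactants: 20 1-(5-hydroxy-7-methoxy-2,2-dimethyl-2H-chromen-6-yl)ethan-1-one
Product: 22 1-(5-hydroxy-7-methoxy-2,2-dimethyl-2H-chromen-6-yl)-3-phenylpropane-1,3-dione, via dilithium dianion 21 (not isolated)
Conditions: LiN(SiMe3)2 (3.3 equiv), THF, −78 to −10 °C; PhCOCl (1.05 equiv), −78 °C to rt; cold aq. NH4Cl/AcOH
Reagents that add atoms: benzoyl chloride O=C(Cl)c1ccccc1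
Why: Excess amide base forms the phenoxide–enolate dianion 21, whose methyl ketone enolate is benzoylated on carbon, either directly or by O-benzoylation and intramolecular Baker–Venkataraman acyl transfer under the same conditions. The diketone stays protected as its chelated lithium enolate until a cold, weakly acidic quench, which avoids cyclodehydration to the flavone.

## Compound list

1 | ethoxyacetylene | CCOC#C | starting material
2 | acetyl chloride | CC(=O)Cl | starting material
3 | ketene (ethenone) | C=C=O | intermediate (not isolated)
4 | 3-ethoxycyclobut-2-en-1-one | CCOC1=CC(=O)C1 | intermediate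
5 | 3-methoxycyclobut-2-en-1-one | COC1=CC(=O)C1 | intermediate
6 | ethyl 4-methylpent-3-enoate | CCOC(=O)CC=C(C)C | starting material
7 | lithium 1,1-dibromo-5-methylhexa-1,4-dien-2-olate | [Li+].[O-]C(CC=C(C)C)=C(Br)Br | intermediate (not isolated)
8 | lithium 5-methylhex-4-en-1-yn-1-olate | [Li+].[O-]C#CCC=C(C)C | intermediate (not isolated)
9 | triisopropyl[(5-methylhex-4-en-1-yn-1-yl)oxy]silane | CC(C)=CCC#CO[Si](C(C)C)(C(C)C)C(C)C | intermediate
10 | 3-methoxybuta-1,3-dien-1-one, the (1-methoxyvinyl)ketene | COC(=C)C=C=O | intermediate (not isolated)
11 | rac-4-(1-methoxyethenyl)-2-(3-methylbut-2-en-1-yl)-3-[(triisopropylsilyl)oxy]cyclobut-2-en-1-one | O=C1C(CC=C(C)C)=C(O[Si](C(C)C)(C(C)C)C(C)C)C1C(=C)OC | intermediate (not isolated)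
12 | (3E)-5-methoxy-2-(3-methylbut-2-en-1-yl)-3-[(triisopropylsilyl)oxy]hexa-1,3,5-trien-1-one | O=C=C(CC=C(C)C)/C(O[Si](C(C)C)(C(C)C)C(C)C)=C\C(OC)=C | intermediate (not isolated)
13 | 5-methoxy-2-(3-methylbut-2-en-1-yl)-3-[(triisopropylsilyl)oxy]cyclohexa-2,4-dien-1-one | O=C1CC(OC)=CC(O[Si](C(C)C)(C(C)C)C(C)C)=C1CC=C(C)C | intermediate (not isolated)
14 | 5-methoxy-2-(3-methylbut-2-en-1-yl)-3-[(triisopropylsilyl)oxy]phenol | COc1cc(O)c(CC=C(C)C)c(O[Si](C(C)C)(C(C)C)C(C)C)c1 | intermediate
15 | 3-methoxy-6-(3-methylbut-2-en-1-ylidene)-5-[(triisopropylsilyl)oxy]cyclohexa-2,4-dien-1-one | O=C1C=C(OC)C=C(O[Si](C(C)C)(C(C)C)C(C)C)C1=CC=C(C)C | intermediate (not isolated)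
16 | triisopropyl[(7-methoxy-2,2-dimethyl-2H-chromen-5-yl)oxy]silane | COc1cc2c(C=CC(C)(C)O2)c(O[Si](C(C)C)(C(C)C)C(C)C)c1 | intermediate
17 | 7-methoxy-2,2-dimethyl-2H-chromen-5-ol | COc1cc(O)c2C=CC(C)(C)Oc2c1 | intermediate
18 | 5-hydroxy-7-methoxy-2,2-dimethyl-2H-chromene-6-carbaldehyde | COc1cc2c(C=CC(C)(C)O2)c(O)c1C=O | intermediate
19 | rac-6-(1-hydroxyethyl)-7-methoxy-2,2-dimethyl-2H-chromen-5-ol (racemate) | COc1cc2c(C=CC(C)(C)O2)c(O)c1C(C)O | intermediate
20 | 1-(5-hydroxy-7-methoxy-2,2-dimethyl-2H-chromen-6-yl)ethan-1-one | COc1cc2c(C=CC(C)(C)O2)c(O)c1C(C)=O | intermediate
21 | dilithium 7-methoxy-2,2-dimethyl-6-(1-oxidoethenyl)-2H-chromen-5-olate | COc1cc2c(C=CC(C)(C)O2)c([O-])c1C(=C)[O-].[Li+].[Li+] | intermediate (not isolated)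
22 | 1-(5-hydroxy-7-methoxy-2,2-dimethyl-2H-chromen-6-yl)-3-phenylpropane-1,3-dione | COc1cc2c(c(O)c1C(=O)CC(=O)c1ccccc1)C=CC(C)(C)O2 | target

## Step count and least certain steps

Total step count: 10. Longest linear sequence: 9 (steps 1, 2, 4, 5, 6, 7, 8, 9, 10); step 3 is the short second branch.

Step 4 (key step). Ring opening of the alkoxy-substituted cyclobutenone may need temperatures at which the vinylketene oligomerises, at which the siloxyalkyne suffers oxygen-to-carbon silyl migration, or at which the product phenol is acylated by unreacted ketene. Fallback, setting out from 9 and returning at 14: the same vinylketene 10 would be generated at room temperature by photochemical Wolff rearrangement instead of by heating 5. 3,3-Dimethoxybutan-2-one F1 would lose methanol under acid catalysis to give 3-methoxybut-3-en-2-one F2. Its lithium enolate would be trifluoroacetylated with 2,2,2-trifluoroethyl trifluoroacetate to 1,1,1-trifluoro-5-methoxyhex-5-ene-2,4-dione F3. Detrifluoroacetylative diazo transfer with 4-acetamidobenzenesulfonyl azide, Et3N and water would give 1-diazo-3-methoxybut-3-en-2-one F4. Irradiation of F4 with 9 in CH2Cl2, with brief warming if the vinylcyclobutenone stage persists, should lead through 10, 11, 12 and 13 to 14. This photochemical version of the benzannulation is known for unsaturated diazo ketones and alkynes.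

Step 2. Methanol may attack the ring carbonyl or trap a ring-opened ketene, so that the four-membered ring is lost, or the exchange may stop at a mixture of the two vinylogous esters. Fallback, setting out from 4 and returning at 5: cold dilute aqueous HCl would hydrolyse 4 to cyclobutane-1,3-dione F5 (present mainly as its enol), and O-methylation of this vinylogous acid with dimethyl sulfate and K2CO3 in acetone would give 5 by alkylation at methyl rather than by addition–elimination at C3.

Step 3. The carbenoid base may deprotonate the doubly activated methylene of the β,γ-unsaturated ester instead of adding to the carbonyl, with migration of the olefin into conjugation and incomplete homologation; silylation may also occur partly on carbon. Fallback, setting out from 6 and returning at 8 and then 9: i-Bu2AlH at −78 °C would reduce 6 to 4-methylpent-3-enal F6. CBr4 and PPh3 would convert it to 1,1-dibromo-5-methylhexa-1,4-diene F7 (first stage of the Corey–Fuchs reaction), and two equivalents of n-BuLi would give (5-methylhex-4-en-1-yn-1-yl)lithium F8. Oxidation of this acetylide with lithium tert-butyl peroxide (from t-BuOOH and LiN(SiMe3)2) is a known way to ynolates and would give 8, which is silylated to 9 as in step 3.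

Step 1. Ketene made in the flask may dimerise, be lost as a gas or be consumed by acylammonium side reactions before the cycloaddition, and the ynol ether may polymerise. Fallback, setting out from 1 and returning at 4: dichloroketene, from trichloroacetyl chloride and zinc–copper couple in Et2O, would add to 1 to give 4,4-dichloro-3-ethoxycyclobut-2-en-1-one F9, and reductive dechlorination with zinc dust, AcOH and TMEDA in EtOH would give 4.

Step 10. Acylation may partition between oxygen and carbon or go twice, and the product may cyclodehydrate if the quench is too acidic or warm. Fallback, setting out from 20 and returning at 22: benzoyl chloride in pyridine would give 6-acetyl-7-methoxy-2,2-dimethyl-2H-chromen-5-yl benzoate F10, which is isolated. Powdered KOH in pyridine at 50 °C (or KOt-Bu in THF) would then effect the stepwise Baker–Venkataraman O-to-C acyl transfer, followed by a cold acetic acid quench.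

## Further compounds

F1 | step 4 | 3,3-dimethoxybutan-2-one | COC(C)(OC)C(C)=O
F2 | step 4 | 3-methoxybut-3-en-2-one | COC(=C)C(C)=O
F3 | step 4 | 1,1,1-trifluoro-5-methoxyhex-5-ene-2,4-dione | COC(=C)C(=O)CC(=O)C(F)(F)F
F4 | step 4 | 1-diazo-3-methoxybut-3-en-2-one | COC(=C)C(=O)C=[N+]=[N-]
F5 | step 2 | cyclobutane-1,3-dione | O=C1CC(=O)C1
F6 | step 3 | 4-methylpent-3-enal | CC(C)=CCC=O
F7 | step 3 | 1,1-dibromo-5-methylhexa-1,4-diene | CC(C)=CCC=C(Br)Br
F8 | step 3 | (5-methylhex-4-en-1-yn-1-yl)lithium | [Li]C#CCC=C(C)C
F9 | step 1 | 4,4-dichloro-3-ethoxycyclobut-2-en-1-one | CCOC1=CC(=O)C1(Cl)Cl
F10 | step 10 | 6-acetyl-7-methoxy-2,2-dimethyl-2H-chromen-5-yl benzoate | COc1cc2c(C=CC(C)(C)O2)c(OC(=O)c2ccccc2)c1C(C)=O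
A1 | alternative 1 | 6-iodo-7-methoxy-5-(methoxymethoxy)-2,2-dimethyl-2H-chromene | COCOc1c(I)c(OC)cc2c1C=CC(C)(C)O2
A2 | alternative 1 | acetophenone | CC(=O)c1ccccc1
A3 | alternative 1 | carbon monoxide | [C-]#[O+]
A4 | alternative 1 | 1-[7-methoxy-5-(methoxymethoxy)-2,2-dimethyl-2H-chromen-6-yl]-3-phenylpropane-1,3-dione | COCOc1c(C(=O)CC(=O)c3ccccc3)c(OC)cc2c1C=CC(C)(C)O2
A5 | alternative 2 | 2,6-dibromo-4-methoxybenzaldehyde | COc1cc(Br)c(C=O)c(Br)c1
A6 | alternative 2 | (Z)-4-(2,6-dibromo-4-methoxyphenyl)-2-methylbut-3-en-2-ol | COc1cc(Br)c(/C=C\C(C)(C)O)c(Br)c1
A7 | alternative 2 | 5-bromo-7-methoxy-2,2-dimethyl-2H-chromene | COc1cc(Br)c2C=CC(C)(C)Oc2c1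
A8 | alternative 3 | 7-methoxy-5-(methoxymethoxy)-2,2-dimethyl-2H-chromene-6-carbaldehyde | COCOc1c(C=O)c(OC)cc2c1C=CC(C)(C)O2
A9 | alternative 3 | (E)-7-methoxy-5-(methoxymethoxy)-2,2-dimethyl-2H-chromene-6-carbaldehyde oxime | COCOc1c(/C=N/O)c(OC)cc2c1C=CC(C)(C)O2
A10 | alternative 3 | 7-methoxy-5-(methoxymethoxy)-2,2-dimethyl-2H-chromene-6-carbonitrile oxide | COCOc1c(C#[N+][O-])c(OC)cc2c1C=CC(C)(C)O2
A11 | alternative 3 | phenylacetylene | C#Cc1ccccc1
A12 | alternative 3 | 3-[7-methoxy-5-(methoxymethoxy)-2,2-dimethyl-2H-chromen-6-yl]-5-phenylisoxazole | COCOc1c(-c3cc(-c4ccccc4)on3)c(OC)cc2c1C=CC(C)(C)O2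
A13 | alternative 3 | (Z)-3-amino-3-[7-methoxy-5-(methoxymethoxy)-2,2-dimethyl-2H-chromen-6-yl]-1-phenylprop-2-en-1-one | COCOc1c(/C(N)=C/C(=O)c3ccccc3)c(OC)cc2c1C=CC(C)(C)O2
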